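| setting | cedar | elm | maple | ash | birch |
|---|---|---|---|---|---|
| L | 150 mM | 300 mM | 150 mM | 150 mM | 150 mM |
| X | 4.50 mM | 4.50 mM | 4.50 mM | 13.0 mM | 4.50 mM |
| Q |  |  | 75.0 mM |  |  |
| time |  |  |  |  | 120 h |

- cedar run (time / h: [Q] / mM): 5.9: 13.1; 12: 23.9; 18: 33.6; 23: 38.8; 29: 46.3; 35: 51.1; 41: 57.3
- elm run (time / h: [Q] / mM): 5.9: 38.1; 12: 66.2; 18: 86.4; 23: 99.5; 29: 113.5; 35: 124.5; 41: 134.0
- maple run (time / h: [Q] / mM): 5.9: 88.3; 12: 98.3; 18: 108.0; 23: 114.1; 29: 120.5; 35: 126.4; 41: 131.7
- ash run (time / h: [Q] / mM): 5.9: 28.9; 12: 47.1; 18: 61.5; 23: 68.9; 29: 78.3; 35: 83.3; 41: 89.7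

(readings scatter by 0.4 mM)

- Overall: L -> Q, with X as catalyst.
- Constant volume, constant temperature.
- A reading of a species includes what of it is bound.
- An order is taken over about fifteen percent of the charge, up and down.

- apparent order in [X] of the starting rate, round the charge of the cedar run (the rate where two percent of its L have turned into Q)
- apparent order in [L] of the starting rate, round the charge of the cedar run (the rate where two percent of its L have turned into Q) (one fixed amount of Q, the same in the runs compared)
- Q in the birch run at 120 h, as a share of the L charged

At 41 h, the last reading of the cedar run, c_Q stands at 57.3 mM, so 92.7 mM of the L charged remain unturned. The ratio c_Q/c_L is worth following: in a flask charged without Q, for a rate κ·c_L² with constant κ, it equals θ = κ·c(L, start)·t, a dimensionless number that folds charge and time together. The share turned is then θ/(1+θ).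

Written as θ = t/τ, the number has one clock: τ, the time at which Q made equals L left, estimated from the last cedar reading as 66.3 h. This is the second-order half-life. At the first cedar reading the ratio is 0.0957, which gives τ = 61.7 h, so τ as read from these two cedar readings drifts upward.

Freezing τ puts the birch run, charged as the cedar run, at an estimated θ = 1.81 at 120 h, and this reckoning gives 64.4%.

Is one number enough? Across added Q it holds at the last reading: the maple run has made 56.7 mM by 41 h, about the same as the 57.3 mM of the cedar run. Across charge it does not: for the elm run, with twice the L, τ scaled by the charge gives 166 mM at 41 h, yet the elm reading is 134.0 mM, which is less.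

The first readings give the ratio as 0.145 in the elm run and 0.239 in the ash run. Against the cedar run, and over the whole span of these charges, these read as an order in L of 1.60 and an order in X of 0.861.

The forecast, on “roughly second order in L with mild catalyst decay”, gives 0.86 in X, 1.7 in L and 59% (54% to 65%), a share lower than the 64.4% reckoned here.

The simulation gives 0.75 in X, 1.7 in L and 62.4% for the birch run.

X + L ⇌ XL, settled at all times (0.7370 M⁻¹); XL + L ⇌ XL2, settled at all times (1.420 M⁻¹); XL2 → Q + XL (20.45 h⁻¹); XL → Ek + L (0.2059 h⁻¹); L → Q (0.004104 h⁻¹) That share means θ = 1.66 at 120 h, below the frozen 1.81, and so an effective τ of 72.3 h. In the cedar run, Q made comes to half of the L charged at 71.0 h, later than the frozen 66.3 h. In the elm run, τ scaled by the charge gives 33.2 h, while the same mark is reached later, at 54.0 h.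

Readings and results stem from a simulated flask with constants of no real substance; scatter was added.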